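**Retrosynthetic overview**

1. The target is a cyclic peroxy-hemiketal. The last disconnections are a C3 ethyl ketal and C1 ethyl ester (hydrolysis), and before them the C6–CH3 bond, made by methyl delivery to the C6 peroxycarbenium ion of a 3,6-diethoxy-1,2-dioxane.
2. Key disconnection: the 1,2-dioxane is cut at O–C6 and at C3–C4 into a C3–O–O "carbonyl-oxide equivalent" (a malonate ortho ester plus Me3SiOOSiMe3) and a C4–C5–C6 ketone homoenolate equivalent, an α-siloxy allylsilane.
3. Enabling feature: both ring carbons flanking the O–O bond (C3 and C6) are fully substituted and oxygen-bearing. With C6 raised to the ketone (ketal) level, ring atoms C3–C4–C5–C6 are a masked 1,4-dicarbonyl; C4 is then the β (homoenolate) carbon of the C6 carbonyl and C3 an acyl cation carrying the peroxide.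
4. Stereocentres: C8 from (R)-citronellal; the silicon-bearing carbinol by ligand-controlled alkynylation; C4 by anti SE2′ chirality transfer from it; C6 by axial methylation relayed from C4; C3 by anomeric equilibration.
5. Ring order: the only ring, the 1,2-dioxane, is closed in the key step.

Key step: step 9

Remark: locants follow the acid chain (C1 carboxyl, C3 hemiketal carbon, C4 CHMe, C6 quaternary peroxy carbon, C8 side-chain CHMe); (R)-citronellal of high enantiomeric purity is assumed.

Step 1
Reactants: 1 (R)-citronellal; 2 6-phenylhex-1-ene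
Product: 3 (3R)-3-methyl-11-phenylundec-6-enal (E/Z mixture)
Conditions: second-generation Grubbs catalyst RuCl2(=CHPh)(PCy3)(H2IMes) (3 mol %), 2 (3 equiv), CH2Cl2, 40 °C
Reagents that add atoms: none
Why: Olefin cross-metathesis of the prenyl-type alkene of 1 with the terminal alkene 2 is driven by loss of isobutene and tolerates the aldehyde, and the C8 stereocentre is carried in unchanged from 1.

Step 2
Reactants: 3 (3R)-3-methyl-11-phenylundec-6-enal
Product: 4 (3R)-3-methyl-11-phenylundecanal
Conditions: H2 (1 atm), 5% Pd/C, EtOAc, 23 °C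
Reagents that add atoms: none
Why: Heterogeneous catalytic hydrogenation should saturate the disubstituted alkene (both geometric isomers converge) faster than it touches the aliphatic aldehyde or the arene.

Step 3
Reactants: 4 (3R)-3-methyl-11-phenylundecanal
Product: 5 (3R)-1-[dimethyl(phenyl)silyl]-3-methyl-11-phenylundecan-1-ol (both C1 epimers)
Conditions: PhMe2SiLi (1.2 equiv, THF solution), THF, −78 °C; aq. NH4Cl
Reagents that add atoms: dimethylphenylsilyllithium, [Li][Si](C)(C)c1ccccc1
Why: 1,2-Addition of a silyllithium to an aldehyde gives the α-silyl carbinol, whose new centre is immaterial because it is oxidised in the next step.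

Step 4
Reactants: 5 (3R)-1-[dimethyl(phenyl)silyl]-3-methyl-11-phenylundecan-1-ol
Product: 6 (3R)-1-[dimethyl(phenyl)silyl]-3-methyl-11-phenylundecan-1-one
Conditions: (COCl)2, DMSO, CH2Cl2, −78 °C; Et3N, −78 → 0 °C
Reagents that add atoms: none
Why: Swern oxidation of an α-silyl carbinol is a standard entry to acylsilanes and avoids the free alkoxide that would trigger Brook rearrangement.

Step 5
Reactants: 6 (3R)-1-[dimethyl(phenyl)silyl]-3-methyl-11-phenylundecan-1-one; 7 propyne
Product: 8 (4S,6R)-4-[dimethyl(phenyl)silyl]-6-methyl-14-phenyltetradec-2-yn-4-ol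
Conditions: 7 (3 equiv), ZnEt2 (2.5 equiv), ProPhenol ligand (20 mol %, enantiomer chosen for the 4S carbinol), toluene, 0 °C; aq. NH4Cl at 0 °C
Reagents that add atoms: none
Why: Ligand-controlled addition of an alkynylzinc to the acylsilane (catalytic asymmetric alkynylation) should set the tertiary α-silyl carbinol by reagent control, the remote C8 methyl having little say, and the cold quench keeps the zinc alkoxide from Brook rearrangement.

Step 6
Reactants: 8 (4S,6R)-4-[dimethyl(phenyl)silyl]-6-methyl-14-phenyltetradec-2-yn-4-ol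
Product: 9 (4S,6R)-4-[dimethyl(phenyl)silyl]-6-methyl-14-phenyl-4-(trimethylsilyloxy)tetradec-2-yne
Conditions: N-(trimethylsilyl)imidazole (2 equiv), CH2Cl2, 23 °C
Reagents that add atoms: N-(trimethylsilyl)imidazole, C[Si](C)(C)n1ccnc1
Why: Neutral O-silylation with a silylimidazole never forms the alkoxide, so the carbinol configuration and the C–Si bond should be kept.

Step 7
Reactants: 9 (4S,6R)-4-[dimethyl(phenyl)silyl]-6-methyl-14-phenyl-4-(trimethylsilyloxy)tetradec-2-yne
Product: 10 (2Z,4S,6R)-4-[dimethyl(phenyl)silyl]-6-methyl-14-phenyl-4-(trimethylsilyloxy)tetradec-2-ene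
Conditions: H2 (1 atm), Lindlar catalyst (Pd/CaCO3 poisoned with Pb(OAc)2), quinoline, hexane, 23 °C
Reagents that add atoms: none
Why: Lindlar semihydrogenation adds hydrogen syn and should give the (Z)-alkene, the geometry that later steers the chirality transfer.

Step 8
Reactants: 11 ethyl 3,3-diethoxyacrylate
Product: 12 ethyl 3,3,3-triethoxypropanoate
Conditions: EtOH (5 equiv), pyridinium p-toluenesulfonate (2 mol %), CH2Cl2, 23 °C
Reagents that add atoms: ethanol, CCO
Why: Acid-catalysed addition of an alcohol to the ketene acetal (C-protonation, then capture of the dialkoxycarbenium ion) gives the ortho ester that supplies C1–C3 at the acid oxidation level.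

Step 9
Reactants: 10 (2Z,4S,6R)-4-[dimethyl(phenyl)silyl]-6-methyl-14-phenyl-4-(trimethylsilyloxy)tetradec-2-ene; 12 ethyl 3,3,3-triethoxypropanoate; 13 bis(trimethylsilyl) peroxide
Product: 16 ethyl 2-[(4R)-3,6-diethoxy-4-methyl-6-[(2R)-2-methyl-10-phenyldecyl]-1,2-dioxan-3-yl]acetate (C3/C6 epimer mixture), via silylperoxy ortho ester 14 (not isolated), via silyl enol ether adduct 15 (not isolated)
Conditions: 12 (1.2 equiv), 13 (1.2 equiv), Me3SiOTf (1.2 equiv), CH2Cl2, −78 °C, 30 min; 10, −78 → −40 °C; EtOH (3 equiv), −40 → 0 °C; Et3N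
Reagents that add atoms: ethanol, CCO
Why: Proposed new method: Me3SiOTf should exchange one ethoxy group of 12 for the silylperoxy group of 13 (giving 14) and ionise a second one to an ethoxy(silylperoxy)carbenium ion, which the γ-carbon of allylsilane 10 attacks in an anti SE2′ (Hosomi–Sakurai) step to give silyl enol ether 15 (C3–C4 bond); ethanol then releases triflic acid, C5 is protonated, and the tethered silylperoxy oxygen captures the C6 oxocarbenium ion (O–C6 bond), the silyl ketal exchanging to the ethyl ketal. The closest known reactions are the Lewis-acid-mediated allylation of peroxycarbenium ions by allylsilanes, the Hosomi–Sakurai reaction of ortho esters, the (3+2) annulation of silylperoxy carbenium ions with alkenes to 1,2-dioxolanes and the acid-catalysed peroxyketalisation of enol ethers; new is their combination into a formal (3+3) annulation with a ketone homoenolate equivalent. The 1,2-dioxane is closed by the second event alone, a 6-exo-trig attack of oxygen on the C6 oxocarbenium carbon. C4 is set by 1,3-chirality transfer from the silicon-bearing carbon: the C–Si bond lies anti to the incoming electrophile and A(1,3) strain with the cis methyl of the (Z)-alkene should put the small siloxy group, not the chain, in the inside position, so the (S)-silane should give (4R), while C3 and C6 are ketal carbons whose configuration is irrelevant here (C6 is reset in step 10, C3 equilibrates in step 12). The step needs γ-regioselectivity (secured by the β-silyl effect), capture of the carbenium ion by 10 and not by the more nucleophilic enol ether 15 (limiting electrophile, low temperature, hindered C5), and ring closure in preference to loss of the peroxide to ethanol (intramolecularity).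

Step 10
Reactants: 16 ethyl 2-[(4R)-3,6-diethoxy-4-methyl-6-[(2R)-2-methyl-10-phenyldecyl]-1,2-dioxan-3-yl]acetate
Product: 17 ethyl 2-[(4R,6S)-3-ethoxy-4,6-dimethyl-6-[(2R)-2-methyl-10-phenyldecyl]-1,2-dioxan-3-yl]acetate (C3 epimer mixture)
Conditions: AlMe3 (3 equiv), CH2Cl2, −78 → −30 °C; aq. NaHCO3
Reagents that add atoms: trimethylaluminium, C[Al](C)C
Why: Proposed new method: AlMe3 should ionise the C6 ethoxy group (the C6 peroxycarbenium ion is dialkyl-stabilised, whereas ionisation at C3 is retarded by the electron-withdrawing CH2CO2Et group) and deliver methyl along the axial trajectory of the half-chair with the C4 methyl pseudo-equatorial, that is trans to the C4 methyl, which sets (6S); the closest known reactions are the Lewis-acid-mediated substitution of 3-alkoxy-1,2-dioxolanes and 1,2-dioxanes by allylsilanes via cyclic peroxycarbenium ions and the AlMe3 methylation of cyclic ketals via oxocarbenium ions.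

Step 11
Reactants: 17 ethyl 2-[(4R,6S)-3-ethoxy-4,6-dimethyl-6-[(2R)-2-methyl-10-phenyldecyl]-1,2-dioxan-3-yl]acetate
Product: 18 2-[(4R,6S)-3-ethoxy-4,6-dimethyl-6-[(2R)-2-methyl-10-phenyldecyl]-1,2-dioxan-3-yl]acetic acid
Conditions: LiOH (3 equiv), THF/H2O (3:1), 0 °C; 1 M HCl to pH 4
Reagents that add atoms: lithium hydroxide, [Li+].[OH-]
Why: Saponification is run while C3 is still a full ketal, so no hydroperoxy ketone can open and epimerise C4, and neither peroxide carbon bears a hydrogen for a Kornblum–DeLaMare fragmentation.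

Step 12
Reactants: 18 2-[(4R,6S)-3-ethoxy-4,6-dimethyl-6-[(2R)-2-methyl-10-phenyldecyl]-1,2-dioxan-3-yl]acetic acid
Product: 19 2-[(3S,4R,6S)-3-hydroxy-4,6-dimethyl-6-[(2R)-2-methyl-10-phenyldecyl]-1,2-dioxan-3-yl]acetic acid
Conditions: AcOH/THF/H2O (3:1:1), 23 °C
Reagents that add atoms: water, O
Why: Acid-catalysed hydrolysis of the peroxyketal (transketalisation with water via the C3 peroxycarbenium ion) should give the hemiketal, whose C3 settles under thermodynamic control as the (3S) anomer with axial hydroxyl (anomeric effect) and equatorial CH2CO2H, C4 methyl and C6 chain.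

**Compound list**

1 | (R)-citronellal | C[C@H](CCC=C(C)C)CC=O | starting material
2 | 6-phenylhex-1-ene | C=CCCCCc1ccccc1 | starting material
3 | (3R)-3-methyl-11-phenylundec-6-enal | C[C@H](CCC=CCCCCc1ccccc1)CC=O | intermediate
4 | (3R)-3-methyl-11-phenylundecanal | C[C@H](CCCCCCCCc1ccccc1)CC=O | intermediate
5 | (3R)-1-[dimethyl(phenyl)silyl]-3-methyl-11-phenylundecan-1-ol | C[C@H](CCCCCCCCc1ccccc1)CC(O)[Si](C)(C)c1ccccc1 | intermediate
6 | (3R)-1-[dimethyl(phenyl)silyl]-3-methyl-11-phenylundecan-1-one | C[C@H](CCCCCCCCc1ccccc1)CC(=O)[Si](C)(C)c1ccccc1 | intermediate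
7 | propyne | CC#C | starting material
8 | (4S,6R)-4-[dimethyl(phenyl)silyl]-6-methyl-14-phenyltetradec-2-yn-4-ol | C[C@H](CCCCCCCCc1ccccc1)C[C@@](O)(C#CC)[Si](C)(C)c1ccccc1 | intermediate
9 | (4S,6R)-4-[dimethyl(phenyl)silyl]-6-methyl-14-phenyl-4-(trimethylsilyloxy)tetradec-2-yne | C[C@H](CCCCCCCCc1ccccc1)C[C@@](O[Si](C)(C)C)(C#CC)[Si](C)(C)c1ccccc1 | intermediate
10 | (2Z,4S,6R)-4-[dimethyl(phenyl)silyl]-6-methyl-14-phenyl-4-(trimethylsilyloxy)tetradec-2-ene | C[C@H](CCCCCCCCc1ccccc1)C[C@@](O[Si](C)(C)C)(/C=C\C)[Si](C)(C)c1ccccc1 | intermediate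
11 | ethyl 3,3-diethoxyacrylate | CCOC(=O)C=C(OCC)OCC | starting material
12 | ethyl 3,3,3-triethoxypropanoate | CCOC(=O)CC(OCC)(OCC)OCC | intermediate
13 | bis(trimethylsilyl) peroxide | C[Si](C)(C)OO[Si](C)(C)C | starting material
14 | ethyl 3,3-diethoxy-3-(trimethylsilylperoxy)propanoate | CCOC(=O)CC(OCC)(OCC)OO[Si](C)(C)C | intermediate
15 | ethyl (4R,8R)-3-ethoxy-4,8-dimethyl-16-phenyl-6-(trimethylsilyloxy)-3-(trimethylsilylperoxy)hexadec-5-enoate | CCOC(=O)CC(OCC)(OO[Si](C)(C)C)[C@H](C)C=C(O[Si](C)(C)C)C[C@H](C)CCCCCCCCc1ccccc1 | intermediate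
16 | ethyl 2-[(4R)-3,6-diethoxy-4-methyl-6-[(2R)-2-methyl-10-phenyldecyl]-1,2-dioxan-3-yl]acetate | C[C@H](CCCCCCCCc1ccccc1)CC1(OCC)C[C@@H](C)C(OCC)(CC(=O)OCC)OO1 | intermediate
17 | ethyl 2-[(4R,6S)-3-ethoxy-4,6-dimethyl-6-[(2R)-2-methyl-10-phenyldecyl]-1,2-dioxan-3-yl]acetate | C[C@H](CCCCCCCCc1ccccc1)C[C@@]1(C)C[C@@H](C)C(OCC)(CC(=O)OCC)OO1 | intermediate
18 | 2-[(4R,6S)-3-ethoxy-4,6-dimethyl-6-[(2R)-2-methyl-10-phenyldecyl]-1,2-dioxan-3-yl]acetic acid | C[C@H](CCCCCCCCc1ccccc1)C[C@@]1(C)C[C@@H](C)C(OCC)(CC(=O)O)OO1 | intermediate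
19 | 2-[(3S,4R,6S)-3-hydroxy-4,6-dimethyl-6-[(2R)-2-methyl-10-phenyldecyl]-1,2-dioxan-3-yl]acetic acid | C[C@H](CCCCCCCCc1ccccc1)C[C@@]1(C)C[C@@H](C)[C@](O)(CC(=O)O)OO1 | target

**Step count and risks**

Total step count: 12. Longest linear sequence: 11 (steps 1–7 and 9–12).

The three steps most likely to fail:

Step 9 (proposed new method). The carbenium ion may be consumed by the silyl enol ether intermediate (double alkylation at C5), the allylsilane may be protodesilylated or ionised at its tertiary siloxy group, the peroxide may be lost to ethanol before ring closure, and the chirality transfer may be eroded if the chain competes with the siloxy group for the inside position. The fallback uses known chemistry, sets out from 4 and comes back at 16. Addition of (E)-prop-1-enylmagnesium bromide to 4 should give (2E,6R)-6-methyl-14-phenyltetradec-2-en-4-ol F1, and MnO2 oxidation the enone (2E,6R)-6-methyl-14-phenyltetradec-2-en-4-one F2. A cinchona-derived primary-amine (iminium) catalysed Michael addition of nitromethane then forms the C3–C4 bond and sets C4, giving (2R,6R)-2,6-dimethyl-1-nitro-14-phenyltetradecan-4-one F3. A Nef reaction (NaOMe, then cold aqueous H2SO4) should give (2R,6R)-2,6-dimethyl-4-oxo-14-phenyltetradecanal F4, and Roskamp homologation (ethyl diazoacetate, SnCl2) ethyl (4R,8R)-4,8-dimethyl-3,6-dioxo-16-phenylhexadecanoate F5. This 1,4-diketone is closed to 16 with H2O2 and catalytic H2SO4 in EtOH (peroxyketalisation of a 1,4-dicarbonyl).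

Step 10 (proposed new method). Ionisation may occur at C3 instead of C6 (methyl then enters at the wrong ketal carbon or the exocyclic enoate forms), the organoaluminium may cleave the O–O bond, and the facial preference of the peroxycarbenium ion may be lower than the half-chair model suggests. The fallback uses known chemistry, sets out from 4 and comes back at 17; it passes through F1 to F5 as described for step 9. Wittig methylenation of the isolated C6 ketone of F5 (Ph3P=CH2, 2.2 equiv, the β-keto ester being held as its enolate) should give ethyl (4R)-4-methyl-6-[(2R)-2-methyl-10-phenyldecyl]-3-oxohept-6-enoate F6. Isayama–Mukaiyama hydroperoxysilylation (Co(thd)2, O2, Et3SiH) should give ethyl (4R,8R)-4,6,8-trimethyl-3-oxo-16-phenyl-6-(triethylsilylperoxy)hexadecanoate F7. Camphorsulfonic acid in EtOH closes it onto the C3 ketone to 17 together with its C6 epimer ethyl 2-[(4R,6R)-3-ethoxy-4,6-dimethyl-6-[(2R)-2-methyl-10-phenyldecyl]-1,2-dioxan-3-yl]acetate F8, from which 17 is separated by chromatography.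

Step 5. Facial discrimination at the acylsilane carbonyl may be poor for this aliphatic substrate, and the zinc alkoxide may undergo Brook rearrangement before the quench. The fallback sets out from 6 and comes back at 8: uncatalysed addition of prop-1-ynylmagnesium bromide in THF at −78 °C with a cold quench should give 8 and its carbinol epimer (4R,6R)-4-[dimethyl(phenyl)silyl]-6-methyl-14-phenyltetradec-2-yn-4-ol F9 as diastereomers (the C8 centre makes them separable), and 8 is isolated by chromatography.

**Further compounds**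

F1 | step 9 | (2E,6R)-6-methyl-14-phenyltetradec-2-en-4-ol | C[C@H](CCCCCCCCc1ccccc1)CC(O)/C=C/C
F2 | step 9 | (2E,6R)-6-methyl-14-phenyltetradec-2-en-4-one | C[C@H](CCCCCCCCc1ccccc1)CC(=O)/C=C/C
F3 | step 9 | (2R,6R)-2,6-dimethyl-1-nitro-14-phenyltetradecan-4-one | C[C@H](CCCCCCCCc1ccccc1)CC(=O)C[C@@H](C)C[N+](=O)[O-]
F4 | step 9 | (2R,6R)-2,6-dimethyl-4-oxo-14-phenyltetradecanal | C[C@H](CCCCCCCCc1ccccc1)CC(=O)C[C@@H](C)C=O
F5 | step 9 | ethyl (4R,8R)-4,8-dimethyl-3,6-dioxo-16-phenylhexadecanoate | C[C@H](CCCCCCCCc1ccccc1)CC(=O)C[C@@H](C)C(=O)CC(=O)OCC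
F6 | step 10 | ethyl (4R)-4-methyl-6-[(2R)-2-methyl-10-phenyldecyl]-3-oxohept-6-enoate | C=C(C[C@H](C)CCCCCCCCc1ccccc1)C[C@@H](C)C(=O)CC(=O)OCC
F7 | step 10 | ethyl (4R,8R)-4,6,8-trimethyl-3-oxo-16-phenyl-6-(triethylsilylperoxy)hexadecanoate | CC[Si](CC)(CC)OOC(C)(C[C@H](C)CCCCCCCCc1ccccc1)C[C@@H](C)C(=O)CC(=O)OCC
F8 | step 10 | ethyl 2-[(4R,6R)-3-ethoxy-4,6-dimethyl-6-[(2R)-2-methyl-10-phenyldecyl]-1,2-dioxan-3-yl]acetate | C[C@H](CCCCCCCCc1ccccc1)C[C@]1(C)C[C@@H](C)C(OCC)(CC(=O)OCC)OO1
F9 | step 5 | (4R,6R)-4-[dimethyl(phenyl)silyl]-6-methyl-14-phenyltetradec-2-yn-4-ol | C[C@H](CCCCCCCCc1ccccc1)C[C@](O)(C#CC)[Si](C)(C)c1ccccc1
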